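## Structural features

The target consists of two 7,8,4'-trihydroxyflavan-3,4-diol units whose C4 carbons share a single ether oxygen (C4–O–C4). In each unit ring C is a dihydropyran with three adjacent stereocentres: C2 carries the 4-hydroxyphenyl ring B, C3 a free hydroxyl and C4 the bridging oxygen. The unit written first in the structure, called unit A here, is (2R,3R,4R) and therefore all-cis, whereas unit B is (2S,3R,4R) and therefore 2,3-trans and 3,4-cis, so the two units differ only at C2. Each ring A is a 1,2,3-trioxygenated benzene with O1 on C8a, free hydroxyls on C8 and C7, and C4a, ortho to C8a, bonded to C4. The fragile parts are the two catechols (oxidation, base), the 4-hydroxybenzylic C2–O1 bonds and above all the doubly benzylic C4–O–C4 ether, in which each C4 is ortho and para to oxygen donors of ring A and ionises easily. The real difficulty is an unsymmetrical ether between two secondary carbons of defined configuration at the most ionisable positions of the molecule, flanked by opposite C2 configurations. The key step uses the substitution pattern of ring A: a hydroxyl on C8a, oxygens on C8 and C7 and a carbon substituent on C4a are what a 2,3-dialkoxy-4-alkenylcyclobutenone delivers on ring expansion, so both rings A can be grown last on an ether whose C4 carbons are still only propargylic or allylic.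

## Logic of the disconnections

36 to 35: the eight benzyl–oxygen bonds are cut (six on phenols, two on the C3 hydroxyls). One protecting group that leaves every hydroxyl in a single neutral operation suits the catechols and the C4–O–C4 ether, and the gain is an oxidation-stable, lipophilic precursor. The forward step must stop before the secondary benzylic C4–O and C2–O1 bonds are hydrogenolysed.

35 to 34: the O1–C2 bond of each unit is cut. Closing each pyran by SN2 attack of the C8a phenol on C2 with inversion lets the 2,3-cis unit and the 2,3-trans unit come from C2-epimeric carbinols with identical C3 and C4, and both heterocycles disappear. The forward step must invert cleanly at a 4-alkoxybenzylic carbon and close a six-membered ring within each arm only.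

34 to 33: the two O–Si bonds at C2 are cut, so that C2 stays masked until the phenols exist. The forward desilylation must not turn the ortho-hydroxybenzylic C4 ether into a quinone methide.

33 to 29 and 4: C5–C6 and C4a–C8a of both rings A are cut. Both aromatic rings A vanish in one operation, leaving an acyclic ether whose C4 carbons are not benzylic and a four-carbon unit that traces back to 1. The forward step is a twofold coupling and ring expansion that must run under neutral conditions and leave six preset stereocentres alone.

29 to 28 to 27: the C–Sn bonds and then the C(sp)–Si bonds are cut. A terminal alkyne is the simplest precursor of an (E)-alkenylstannane, and the silyl caps are kept through the ether union to block SN2' attack and acetylide formation. The forward hydrostannation must be terminal and syn on both arms, which is why a bulky phosphine is specified.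

27 to 16 and 25: the C4–O bond on the unit B arm is cut. Both carbons are secondary and propargylic, so displacement of a triflate by an alkoxide with inversion is feasible, and the route splits into two arms of equal size. Because the displacement inverts the triflate carbon, 25 must carry (S) at C4 while 16 carries the final (R), so the two partners differ at C2 and at C4. The forward step must be SN2 without elimination or silyl migration.

16 to 15 to 12 and 13: the C4–H bond and then the C4–C(sp) bond are cut. Reduction of an ynone under chelation by the C3 benzyloxy group gives the 3,4-anti relationship that the alkoxide partner needs. The forward reduction requires zinc to chelate only the C3 oxygen, which the silyl ether at C2 ensures.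

25 to 22 and 13, and 22 to 21: the C4–C(sp) bond is cut at the aldehyde stage. Chelation-controlled alkynylation gives the opposite, 3,4-syn relationship from the same kind of intermediate. The aldehyde must not epimerise at C3 before it reacts.

12 to 11 to 10 to 7 and 8, and 21 to 20 to 19 to 18 and 8: the C2–C3 bond of each arm is cut. Two glycolate aldol reactions on the same aldehyde set C3 identically and C2 oppositely, anti with one antipode of the auxiliary and syn with the other. The amide exchange prepares both arms for an acetylide or a hydride. 7 and 18 are cut at the N–acyl bond to 5 or 17 and 6.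

4 to 3 to 2 to 1: the C–Cl bond, the carbinol C–H bond and the two O–benzyl bonds are cut, which leads to 1. The substitution at the carbinol must not cost an enol ether benzyl group.

## Other disconnections considered

Alternative 1: The cut is the C3=C4 bond of a flav-3-ene form of unit B, which is grown on a complete, protected unit A whose O4 already carries ring A of unit B as an aroyl ester. In the forward direction an excess of Cp2Ti(CH2)ClAlMe2 A2 would methylenate the ester carbonyl, and the enol ether so formed would close by metathesis onto the vinyl group of a 1-arylallyl ether on the C8a oxygen, giving the 4-alkoxy-2H-chromene A1. In its favour, C4 of unit B enters as a carboxyl carbon, so the bond between the units is made by simple acylation with no stereochemical demand. On this point the alternative is the better plan, because the chosen route makes the same bond by SN2 displacement at a hindered secondary carbon. C2 of unit B could come from an enantioenriched allylic ether, which is equal in reliability to the aldol control used here. Against it, A1 still lacks the C3 oxygen and the C3 and C4 stereocentres of unit B. A syn hydroboration on the face away from the C2 aryl group would place the C3 hydroxyl trans to the C4 oxygen, whereas unit B needs them cis, so an epoxidation and a reductive opening with inversion at an acetal-like, benzylic C4 would be needed. Unit A would have to be made separately as an all-cis diol with O3 and O4 told apart, and its benzylic C4–O bond would have to survive an excess of the Lewis acidic A2. In comparison, neither key step creates a stereocentre, but the chosen plan has all six in place beforehand while the alternative leaves two for the most ionisable position. In structure the alternative keeps ring A aromatic throughout, whereas the chosen plan keeps C4 non-benzylic until the end. The two are equal in convergence, and the alternative is unlikely to be shorter once unit A and the adjustment after cyclisation are counted.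

Alternative 2: The cut is O1–C2 in both units, with C2 and C3 of each arm stored as an epoxide, cis on one arm and trans on the other. In the forward direction a catalytic amount of camphorsulfonic acid A4 would let the two C8a phenols open the epoxides at their benzylic carbons with inversion, closing both rings C and giving the tetrabenzyl ether bis(pivalate) A3 with free C3 hydroxyls. In its favour, one ring closure sets C2 and uncovers the C3 hydroxyl, so no C3 protecting group, no C2 silyl ether and no separate activation are needed. The pivalates on ring B also damp cation formation at C2, a safeguard that the Mitsunobu closure of the chosen plan lacks. In these respects the alternative is the better one. Against it, 6-endo opening has to win over 5-exo attack at C3 and depends on the same benzylic activation that the pivalates weaken. A cis aryl epoxide opens with less stereochemical fidelity than a trans one, and it is the cis epoxide that must deliver the all-cis unit A. Two epoxides of different geometry would have to be installed with control in one molecule, and the C4–O–C4 ether would have to be made and carried through acid while each C4 is benzylic to a ring with a free ortho hydroxyl. In comparison, the chosen plan keeps C4 non-benzylic until rings A exist and sets C2 and C3 by aldol reactions under auxiliary control. The end game of the alternative is shorter by one step, a point in its favour on step economy, but basic removal of the pivalates from a catechol-rich product is an added hazard and the front end is less certain.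

Alternative 3: The cut is the C2–aryl bond of both units. In the forward direction 4-benzyloxyphenylmagnesium bromide A6 would add to both formyl groups of the ether-linked substrate. Chelation control on the arm with a C3 benzyloxy group would give threo and Felkin–Anh control on the arm with a C3 silyloxy group would give erythro, leading to the diol A5. In its favour, ring B enters last, which is equal or better for analogue work, two stereocentres are set in one operation, and neither tin nor prolonged heating is needed. The end game (phenol release, double Mitsunobu closure with inversion) is the same as in the chosen plan, so the two are equal there. Against it, one set of conditions must enforce chelation on one arm and exclude it on the other, while the C4 ether oxygen is a further chelating site on both. Each aldehyde can epimerise at C3, ring A is present from the start so the ether must be forged between two benzylic, ionisable carbons, and the two different C3 groups cost an extra deprotection. In comparison, stereocontrol at C2 by Grignard addition is less secure than the auxiliary-controlled aldol reactions of the chosen plan, which in turn needs more steps before the union. Mechanistically the alternative relies on substrate control at both new centres, while the chosen key step creates none.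

Key step: step 19

Remark on the chemistry (assumption): in the MgCl2-catalysed anti-aldol reaction of step 5 the glycolyl imide 7 is taken to react with the same facial sense as N-propionyl imides (magnesium-chelated Z enolate, attack on the face opposite the auxiliary benzyl group); 7 and 18 are prepared in steps 4 and 10 and are not bought.

## Route

Step 1
Reactants: 1 squaric acid
Product: 2 3,4-bis(benzyloxy)cyclobut-3-ene-1,2-dione
Conditions: BnOH (excess), toluene, reflux, azeotropic removal of water
Reagents that add atoms: benzyl alcohol, OCc1ccccc1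
Why: Squaric acid is a strong vinylogous acid and esterifies with alcohols under azeotropic removal of water (Fischer-type esterification); benzyl is chosen so that the C7 and C8 oxygens are freed in the final hydrogenolysis.

Step 2
Reactants: 2 3,4-bis(benzyloxy)cyclobut-3-ene-1,2-dione
Product: 3 2,3-bis(benzyloxy)-4-hydroxycyclobut-2-en-1-one (racemic)
Conditions: LiAlH(OtBu)3, THF, −78 °C; then aqueous NH4Cl
Reagents that add atoms: none
Why: One equivalent of the hindered hydride adds 1,2 to one of the two equivalent carbonyl groups and the alkoxide formed shields the second (carbonyl reduction); the neutral quench avoids acid-induced collapse of the hydroxy enol ether to a dione.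

Step 3
Reactants: 3 2,3-bis(benzyloxy)-4-hydroxycyclobut-2-en-1-one
Product: 4 2,3-bis(benzyloxy)-4-chlorocyclobut-2-en-1-one (racemic)
Conditions: PPh3, N-chlorosuccinimide, THF, −20 → 0 °C
Reagents that add atoms: N-chlorosuccinimide, O=C1CCC(=O)N1Cl
Why: Appel-type deoxychlorination: the alkoxyphosphonium salt is displaced by chloride at the activated carbon next to the ketone under non-acidic conditions; the configuration of this carbon is irrelevant because it becomes sp2 in step 19.

Step 4
Reactants: 5 (R)-4-benzyloxazolidin-2-one; 6 (benzyloxy)acetyl chloride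
Product: 7 (R)-4-benzyl-3-[(benzyloxy)acetyl]oxazolidin-2-one
Conditions: n-BuLi, THF, −78 °C; then 6, −78 → 0 °C
Reagents that add atoms: none
Why: N-acylation of the lithiated oxazolidinone by an acid chloride; the auxiliary stereocentre is not involved.

Step 5
Reactants: 7 (R)-4-benzyl-3-[(benzyloxy)acetyl]oxazolidin-2-one; 8 4-(benzyloxy)benzaldehyde
Product: 10 (4R)-4-benzyl-3-[(2S,3S)-2-(benzyloxy)-3-[4-(benzyloxy)phenyl]-3-hydroxypropanoyl]oxazolidin-2-one, via trimethylsilyl ether of the anti aldol adduct 9 (not isolated)
Conditions: MgCl2 (20 mol %), Et3N, Me3SiCl, EtOAc, 23 °C; then 1 M HCl, THF, 0 °C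
Reagents that add atoms: none
Why: Magnesium halide-catalysed direct anti-aldol reaction of an N-acyloxazolidinone with a non-enolisable aromatic aldehyde: soft enolisation gives the magnesium-chelated Z enolate, which should react on the face opposite the auxiliary benzyl group, so the (R)-auxiliary should give the (2S,3S) anti adduct that carries the future C3 and C2 of unit A. Silylation of the aldolate turns the magnesium over and blocks the retro-aldol reaction.

Step 6
Reactants: 10 (4R)-4-benzyl-3-[(2S,3S)-2-(benzyloxy)-3-[4-(benzyloxy)phenyl]-3-hydroxypropanoyl]oxazolidin-2-one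
Product: 11 (2S,3S)-2-(benzyloxy)-3-[4-(benzyloxy)phenyl]-3-hydroxy-N-methoxy-N-methylpropanamide
Conditions: AlMe3, MeNHOMe·HCl, THF, −10 → 0 °C
Reagents that add atoms: N,O-dimethylhydroxylamine hydrochloride, CNOC.Cl
Why: Aluminium amide transamidation, directed to the exocyclic carbonyl by the free beta-hydroxyl, gives the Weinreb amide and releases the auxiliary without touching the alpha centre.

Step 7
Reactants: 11 (2S,3S)-2-(benzyloxy)-3-[4-(benzyloxy)phenyl]-3-hydroxy-N-methoxy-N-methylpropanamide
Product: 12 (2S,3S)-2-(benzyloxy)-3-[4-(benzyloxy)phenyl]-3-[(tert-butyldimethylsilyl)oxy]-N-methoxy-N-methylpropanamide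
Conditions: tBuMe2SiOTf, 2,6-lutidine, CH2Cl2, −78 → 0 °C
Reagents that add atoms: tert-butyldimethylsilyl triflate, CC(C)(C)[Si](C)(C)OS(=O)(=O)C(F)(F)F
Why: Buffered silylation of the secondary benzylic alcohol; the non-chelating silyl ether masks C2 until the pyran closure and leaves the C3 benzyloxy group as the only chelating site for step 9.

Step 8
Reactants: 12 (2S,3S)-2-(benzyloxy)-3-[4-(benzyloxy)phenyl]-3-[(tert-butyldimethylsilyl)oxy]-N-methoxy-N-methylpropanamide; 13 trimethylsilylacetylene
Product: 15 (4S,5S)-4-(benzyloxy)-5-[4-(benzyloxy)phenyl]-5-[(tert-butyldimethylsilyl)oxy]-1-(trimethylsilyl)pent-1-yn-3-one, via [(trimethylsilyl)ethynyl]magnesium bromide 14 (not isolated)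
Conditions: 13, EtMgBr, THF, 0 → 23 °C; then 12, THF, 0 °C; aqueous NH4Cl
Reagents that add atoms: none
Why: The Grignard reagent deprotonates the alkyne, and the alkynylmagnesium bromide acylates on the Weinreb amide, where the magnesium-chelated tetrahedral adduct survives until the quench, so the reaction stops at the ketone (Weinreb ketone synthesis). The weakly basic reagent and the cold, weakly acidic quench guard against epimerisation at C3 and beta-elimination of the silyloxy group.

Step 9
Reactants: 15 (4S,5S)-4-(benzyloxy)-5-[4-(benzyloxy)phenyl]-5-[(tert-butyldimethylsilyl)oxy]-1-(trimethylsilyl)pent-1-yn-3-one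
Product: 16 (3R,4R,5S)-4-(benzyloxy)-5-[4-(benzyloxy)phenyl]-5-[(tert-butyldimethylsilyl)oxy]-1-(trimethylsilyl)pent-1-yn-3-ol
Conditions: Zn(BH4)2 (ethereal solution), Et2O, −78 → −30 °C
Reagents that add atoms: none
Why: Chelation-controlled ketone reduction (Cram chelate): zinc bridges the carbonyl and the C3 benzyloxy oxygen and hydride enters opposite the bulky C2 substituent, which should give the 3,4-anti alcohol with (R)-C4, the configuration that unit A keeps.

Step 10
Reactants: 17 (S)-4-benzyloxazolidin-2-one; 6 (benzyloxy)acetyl chloride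
Product: 18 (S)-4-benzyl-3-[(benzyloxy)acetyl]oxazolidin-2-one
Conditions: n-BuLi, THF, −78 °C; then 6, −78 → 0 °C
Reagents that add atoms: none
Why: N-acylation of the lithiated oxazolidinone, as in step 4, with the antipodal auxiliary.

Step 11
Reactants: 18 (S)-4-benzyl-3-[(benzyloxy)acetyl]oxazolidin-2-one; 8 4-(benzyloxy)benzaldehyde
Product: 19 (4S)-4-benzyl-3-[(2S,3R)-2-(benzyloxy)-3-[4-(benzyloxy)phenyl]-3-hydroxypropanoyl]oxazolidin-2-one
Conditions: Bu2BOTf, Et3N, CH2Cl2, −78 → 0 °C; then 8, −78 → 0 °C; pH 7 buffer, MeOH, H2O2
Reagents that add atoms: none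
Why: Evans syn aldol reaction: the Z boron enolate reacts through a Zimmerman–Traxler chair on the face opposite the auxiliary benzyl group of the dipole-minimised conformer, which should give the (2S,3R) syn adduct. This adduct has the same C3 configuration as 10 and the epimeric C2 carbinol that unit B needs.

Step 12
Reactants: 19 (4S)-4-benzyl-3-[(2S,3R)-2-(benzyloxy)-3-[4-(benzyloxy)phenyl]-3-hydroxypropanoyl]oxazolidin-2-one
Product: 20 (2S,3R)-2-(benzyloxy)-3-[4-(benzyloxy)phenyl]-3-hydroxy-N-methoxy-N-methylpropanamide
Conditions: AlMe3, MeNHOMe·HCl, THF, −10 → 0 °C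
Reagents that add atoms: N,O-dimethylhydroxylamine hydrochloride, CNOC.Cl
Why: Hydroxyl-directed aluminium amide transamidation to the Weinreb amide, as in step 6.

Step 13
Reactants: 20 (2S,3R)-2-(benzyloxy)-3-[4-(benzyloxy)phenyl]-3-hydroxy-N-methoxy-N-methylpropanamide
Product: 21 (2S,3R)-2-(benzyloxy)-3-[4-(benzyloxy)phenyl]-3-[(tert-butyldimethylsilyl)oxy]-N-methoxy-N-methylpropanamide
Conditions: tBuMe2SiOTf, 2,6-lutidine, CH2Cl2, −78 → 0 °C
Reagents that add atoms: tert-butyldimethylsilyl triflate, CC(C)(C)[Si](C)(C)OS(=O)(=O)C(F)(F)F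
Why: Buffered silylation of the benzylic alcohol, as in step 7.

Step 14
Reactants: 21 (2S,3R)-2-(benzyloxy)-3-[4-(benzyloxy)phenyl]-3-[(tert-butyldimethylsilyl)oxy]-N-methoxy-N-methylpropanamide
Product: 22 (2S,3R)-2-(benzyloxy)-3-[4-(benzyloxy)phenyl]-3-[(tert-butyldimethylsilyl)oxy]propanal
Conditions: iBu2AlH, THF, −78 °C; then aqueous potassium sodium tartrate
Reagents that add atoms: none
Why: Reduction of a Weinreb amide stops at the chelated hemiaminal, which gives the aldehyde on work-up; the alpha-alkoxy aldehyde is used at once so that C3 does not epimerise.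

Step 15
Reactants: 22 (2S,3R)-2-(benzyloxy)-3-[4-(benzyloxy)phenyl]-3-[(tert-butyldimethylsilyl)oxy]propanal; 13 trimethylsilylacetylene
Product: 25 (3S,4R,5R)-4-(benzyloxy)-5-[4-(benzyloxy)phenyl]-5-[(tert-butyldimethylsilyl)oxy]-1-(trimethylsilyl)pent-1-yn-3-ol, via lithium (trimethylsilyl)acetylide 23 (not isolated), via [(trimethylsilyl)ethynyl]zinc bromide 24 (not isolated)
Conditions: 13, n-BuLi, Et2O, −78 °C; ZnBr2, 0 °C; then 22, Et2O, −78 → 0 °C
Reagents that add atoms: none
Why: Lithiation of the alkyne and transmetalation with ZnBr2 give the alkynylzinc bromide, which adds to the alpha-alkoxy aldehyde under chelation control in ether (Cram chelate). Zinc bridges the aldehyde and the C3 benzyloxy oxygen and the alkyne adds opposite the C2 substituent, which should give the 3,4-syn alcohol with (S)-C4, the centre that step 16 inverts.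

Step 16
Reactants: 25 (3S,4R,5R)-4-(benzyloxy)-5-[4-(benzyloxy)phenyl]-5-[(tert-butyldimethylsilyl)oxy]-1-(trimethylsilyl)pent-1-yn-3-ol; 16 (3R,4R,5S)-4-(benzyloxy)-5-[4-(benzyloxy)phenyl]-5-[(tert-butyldimethylsilyl)oxy]-1-(trimethylsilyl)pent-1-yn-3-ol
Product: 27 di(pent-1-yn-3-yl) ether whose two groups are (3R,4R,5S)- and (3R,4R,5R)-4-(benzyloxy)-5-[4-(benzyloxy)phenyl]-5-[(tert-butyldimethylsilyl)oxy]-1-(trimethylsilyl)pent-1-yn-3-yl, via propargylic triflate 26 (not isolated)
Conditions: 25, Tf2O, 2,6-di-tert-butyl-4-methylpyridine, CH2Cl2, −78 °C, cold pentane filtration of the pyridinium salt; then added to 16, NaN(SiMe3)2, 15-crown-5, THF, −78 → −20 °C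
Reagents that add atoms: none
Why: Williamson ether synthesis by SN2 displacement of a secondary propargylic triflate by a secondary alkoxide, with inversion at C4 of the triflate arm (S to R) and retention at the alkoxide carbon. The carbon is not benzylic, the slim alkyne favours SN2, the silyl caps block SN2' attack and acetylide formation, and cold generation of the alkoxide suppresses silyl migration.

Step 17
Reactants: 27 bis(silylalkyne) ether
Product: 28 di(pent-1-yn-3-yl) ether whose two groups are (3R,4R,5S)- and (3R,4R,5R)-4-(benzyloxy)-5-[4-(benzyloxy)phenyl]-5-[(tert-butyldimethylsilyl)oxy]pent-1-yn-3-yl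
Conditions: K2CO3, MeOH/THF, 23 °C
Reagents that add atoms: none
Why: Methanolysis of the two C(sp)–Si bonds; the silyl ethers on oxygen and the benzyl ethers are stable to these conditions.

Step 18
Reactants: 28 diyne ether
Product: 29 di(pent-1-en-3-yl) ether whose two groups are (1E,3R,4R,5S)- and (1E,3R,4R,5R)-4-(benzyloxy)-5-[4-(benzyloxy)phenyl]-5-[(tert-butyldimethylsilyl)oxy]-1-(tributylstannyl)pent-1-en-3-yl
Conditions: Bu3SnH, Pd2(dba)3 (2.5 mol %), Cy3P·HBF4, iPr2NEt, CH2Cl2, 0 → 23 °C
Reagents that add atoms: tributyltin hydride, CCCC[SnH](CCCC)CCCC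
Why: Palladium-catalysed syn hydrostannation of terminal alkynes; the bulky tricyclohexylphosphine and the branched propargylic carbons steer tin to the terminal carbon, so both arms should give the (E)-alkenylstannane.

Step 19
Reactants: 29 bis(alkenylstannane) ether; 4 2,3-bis(benzyloxy)-4-chlorocyclobut-2-en-1-one (2.4 equiv)
Product: 33 dipropyl ether whose two groups are (1R,2R,3S)- and (1R,2R,3R)-2-(benzyloxy)-1-[3,4-bis(benzyloxy)-2-hydroxyphenyl]-3-[4-(benzyloxy)phenyl]-3-[(tert-butyldimethylsilyl)oxy]propyl, via bis(4-alkenylcyclobutenone) 30 (not isolated), via bis(dienylketene) 31 (not isolated), via bis(cyclohexa-2,4-dienone) 32 (not isolated)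
Conditions: Pd2(dba)3 (5 mol %), tri(2-furyl)phosphine (20 mol %), dioxane, 50 °C; then 100 °C
Reagents that add atoms: none
Why: Zerovalent palladium inserts into the C–Cl bond of 4, each alkenylstannane of 29 transmetalates with retention of the E geometry, and reductive elimination at the former chlorine-bearing ring carbon forms C5–C6 of each unit (30). On heating, each cyclobutenone undergoes reversible conrotatory 4π ring opening, and the rotamer that turns the alkenyl group inward gives the dienylketene with ketene and alkenyl group cis (31); this is drained by a thermal disrotatory 6π electrocyclisation that forms C4a–C8a and closes ring A of that unit as a six-membered carbocycle (32), and enolisation gives the C8a phenol. The closest known reaction type is the Stille coupling of 4-chlorocyclobutenones with alkenylstannanes followed by thermal ring expansion to phenols, run here on both arms of one substrate. No stereocentre is created, since the sp3 ring carbons of 30 and 32 are lost on aromatisation. Regiochemistry is fixed by connectivity: the ketene carbon can bond only to the alkene carbon that carries C4, so it becomes C8a, the two benzyloxy carbons become C8 and C7, and the formerly stannylated carbon becomes C5. The step needs coupling at the chlorine-bearing carbon and not at the other allyl terminus, which the full substitution and the benzyloxy group of that terminus secure. It also needs the C2, C3 and C4 centres to survive, which the neutral, base-free medium and the non-benzylic nature of C4 up to this point secure. The silyl ethers at C2 leave no hydroxyl in 29 that could trap the ketene before it cyclises.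

Step 20
Reactants: 33 bis(phenol) bis(silyl ether)
Product: 34 dipropyl ether whose two groups are (1R,2S,3S)- and (1R,2S,3R)-2-(benzyloxy)-1-[3,4-bis(benzyloxy)-2-hydroxyphenyl]-3-[4-(benzyloxy)phenyl]-3-hydroxypropyl
Conditions: Bu4NF, AcOH, THF, 0 → 23 °C
Reagents that add atoms: none
Why: Fluoride cleaves the two benzylic silyl ethers (desilylation); the acetic acid buffer keeps the C8a phenols protonated so that they cannot expel the ortho C4 ether oxygen as a quinone methide.

Step 21
Reactants: 34 bis(phenol) diol
Product: 35 (2R,3R,4R)-3,7,8-tris(benzyloxy)-2-[4-(benzyloxy)phenyl]-4-{[(2S,3R,4R)-3,7,8-tris(benzyloxy)-2-[4-(benzyloxy)phenyl]chroman-4-yl]oxy}chromane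
Conditions: PPh3, iPrO2CN=NCO2iPr, THF (0.01 M), 0 → 23 °C
Reagents that add atoms: none
Why: Twofold intramolecular Mitsunobu etherification: each C8a phenol displaces the oxyphosphonium group at its own C2 in a 6-exo-tet SN2 closure with inversion, which turns the (S)-carbinol into the 2,3-cis unit A and the (R)-carbinol into the 2,3-trans unit B. This closure is known for benzyl-protected flavan-3-ols with an electron-rich ring B, and the adjacent benzyloxy group disfavours ionisation at C2.

Step 22
Reactants: 35 octabenzyl ether
Product: 36 (2R,3R,4R)-2-(4-hydroxyphenyl)-4-{[(2S,3R,4R)-3,7,8-trihydroxy-2-(4-hydroxyphenyl)chroman-4-yl]oxy}chromane-3,7,8-triol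
Conditions: H2 (1 atm), Pd(OH)2/C, THF/MeOH, 23 °C
Reagents that add atoms: none
Why: Hydrogenolysis of six aryl benzyl ethers and two secondary alkyl benzyl ethers; the branched, flanked C4–O–C4 and C2–O1 bonds should cleave much more slowly, so the reaction is stopped when the benzyl groups are gone and the catechol product is isolated under argon.

## Compound list

1 | squaric acid | O=C1C(=O)C(O)=C1O | starting material
2 | 3,4-bis(benzyloxy)cyclobut-3-ene-1,2-dione | O=C1C(=O)C(OCc2ccccc2)=C1OCc1ccccc1 | intermediate
3 | 2,3-bis(benzyloxy)-4-hydroxycyclobut-2-en-1-one (racemic) | O=C1C(O)C(OCc2ccccc2)=C1OCc1ccccc1 | intermediate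
4 | 2,3-bis(benzyloxy)-4-chlorocyclobut-2-en-1-one (racemic) | O=C1C(Cl)C(OCc2ccccc2)=C1OCc1ccccc1 | intermediate
5 | (R)-4-benzyloxazolidin-2-one | O=C1N[C@H](Cc2ccccc2)CO1 | starting material
6 | (benzyloxy)acetyl chloride | O=C(Cl)COCc1ccccc1 | starting material
7 | (R)-4-benzyl-3-[(benzyloxy)acetyl]oxazolidin-2-one | O=C(COCc1ccccc1)N1[C@H](Cc2ccccc2)COC1=O | intermediate
8 | 4-(benzyloxy)benzaldehyde | O=Cc1ccc(OCc2ccccc2)cc1 | starting material
9 | (4R)-4-benzyl-3-[(2S,3S)-2-(benzyloxy)-3-[4-(benzyloxy)phenyl]-3-[(trimethylsilyl)oxy]propanoyl]oxazolidin-2-one | c1ccccc1COc1ccc([C@H](O[Si](C)(C)C)[C@H](OCc2ccccc2)C(=O)N2[C@H](Cc3ccccc3)COC2=O)cc1 | intermediate (not isolated)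
10 | (4R)-4-benzyl-3-[(2S,3S)-2-(benzyloxy)-3-[4-(benzyloxy)phenyl]-3-hydroxypropanoyl]oxazolidin-2-one | c1ccccc1COc1ccc([C@H](O)[C@H](OCc2ccccc2)C(=O)N2[C@H](Cc3ccccc3)COC2=O)cc1 | intermediate
11 | (2S,3S)-2-(benzyloxy)-3-[4-(benzyloxy)phenyl]-3-hydroxy-N-methoxy-N-methylpropanamide | c1ccccc1COc1ccc([C@H](O)[C@H](OCc2ccccc2)C(=O)N(C)OC)cc1 | intermediate
12 | (2S,3S)-2-(benzyloxy)-3-[4-(benzyloxy)phenyl]-3-[(tert-butyldimethylsilyl)oxy]-N-methoxy-N-methylpropanamide | c1ccccc1COc1ccc([C@H](O[Si](C)(C)C(C)(C)C)[C@H](OCc2ccccc2)C(=O)N(C)OC)cc1 | intermediate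
13 | trimethylsilylacetylene | C#C[Si](C)(C)C | starting material
14 | [(trimethylsilyl)ethynyl]magnesium bromide | Br[Mg]C#C[Si](C)(C)C | intermediate (not isolated)
15 | (4S,5S)-4-(benzyloxy)-5-[4-(benzyloxy)phenyl]-5-[(tert-butyldimethylsilyl)oxy]-1-(trimethylsilyl)pent-1-yn-3-one | c1ccccc1COc1ccc([C@H](O[Si](C)(C)C(C)(C)C)[C@H](OCc2ccccc2)C(=O)C#C[Si](C)(C)C)cc1 | intermediate
16 | (3R,4R,5S)-4-(benzyloxy)-5-[4-(benzyloxy)phenyl]-5-[(tert-butyldimethylsilyl)oxy]-1-(trimethylsilyl)pent-1-yn-3-ol | c1ccccc1COc1ccc([C@H](O[Si](C)(C)C(C)(C)C)[C@H](OCc2ccccc2)[C@@H](C#C[Si](C)(C)C)O)cc1 | intermediate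
17 | (S)-4-benzyloxazolidin-2-one | O=C1N[C@@H](Cc2ccccc2)CO1 | starting material
18 | (S)-4-benzyl-3-[(benzyloxy)acetyl]oxazolidin-2-one | O=C(COCc1ccccc1)N1[C@@H](Cc2ccccc2)COC1=O | intermediate
19 | (4S)-4-benzyl-3-[(2S,3R)-2-(benzyloxy)-3-[4-(benzyloxy)phenyl]-3-hydroxypropanoyl]oxazolidin-2-one | c1ccccc1COc1ccc([C@@H](O)[C@H](OCc2ccccc2)C(=O)N2[C@@H](Cc3ccccc3)COC2=O)cc1 | intermediate
20 | (2S,3R)-2-(benzyloxy)-3-[4-(benzyloxy)phenyl]-3-hydroxy-N-methoxy-N-methylpropanamide | c1ccccc1COc1ccc([C@@H](O)[C@H](OCc2ccccc2)C(=O)N(C)OC)cc1 | intermediate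
21 | (2S,3R)-2-(benzyloxy)-3-[4-(benzyloxy)phenyl]-3-[(tert-butyldimethylsilyl)oxy]-N-methoxy-N-methylpropanamide | c1ccccc1COc1ccc([C@@H](O[Si](C)(C)C(C)(C)C)[C@H](OCc2ccccc2)C(=O)N(C)OC)cc1 | intermediate
22 | (2S,3R)-2-(benzyloxy)-3-[4-(benzyloxy)phenyl]-3-[(tert-butyldimethylsilyl)oxy]propanal | c1ccccc1COc1ccc([C@@H](O[Si](C)(C)C(C)(C)C)[C@H](OCc2ccccc2)C=O)cc1 | intermediate
23 | lithium (trimethylsilyl)acetylide | [Li]C#C[Si](C)(C)C | intermediate (not isolated)
24 | [(trimethylsilyl)ethynyl]zinc bromide | Br[Zn]C#C[Si](C)(C)C | intermediate (not isolated)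
25 | (3S,4R,5R)-4-(benzyloxy)-5-[4-(benzyloxy)phenyl]-5-[(tert-butyldimethylsilyl)oxy]-1-(trimethylsilyl)pent-1-yn-3-ol | c1ccccc1COc1ccc([C@@H](O[Si](C)(C)C(C)(C)C)[C@H](OCc2ccccc2)[C@H](C#C[Si](C)(C)C)O)cc1 | intermediate
26 | (3S,4S,5R)-4-(benzyloxy)-5-[4-(benzyloxy)phenyl]-5-[(tert-butyldimethylsilyl)oxy]-1-(trimethylsilyl)pent-1-yn-3-yl trifluoromethanesulfonate | c1ccccc1COc1ccc([C@@H](O[Si](C)(C)C(C)(C)C)[C@H](OCc2ccccc2)[C@H](C#C[Si](C)(C)C)OS(=O)(=O)C(F)(F)F)cc1 | intermediate (not isolated)
27 | di(pent-1-yn-3-yl) ether whose two groups are (3R,4R,5S)- and (3R,4R,5R)-4-(benzyloxy)-5-[4-(benzyloxy)phenyl]-5-[(tert-butyldimethylsilyl)oxy]-1-(trimethylsilyl)pent-1-yn-3-yl | c1ccccc1COc1ccc([C@H](O[Si](C)(C)C(C)(C)C)[C@H](OCc2ccccc2)[C@@H](C#C[Si](C)(C)C)O[C@H](C#C[Si](C)(C)C)[C@@H](OCc2ccccc2)[C@H](O[Si](C)(C)C(C)(C)C)c2ccc(OCc3ccccc3)cc2)cc1 | intermediate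
28 | di(pent-1-yn-3-yl) ether whose two groups are (3R,4R,5S)- and (3R,4R,5R)-4-(benzyloxy)-5-[4-(benzyloxy)phenyl]-5-[(tert-butyldimethylsilyl)oxy]pent-1-yn-3-yl | c1ccccc1COc1ccc([C@H](O[Si](C)(C)C(C)(C)C)[C@H](OCc2ccccc2)[C@@H](C#C)O[C@H](C#C)[C@@H](OCc2ccccc2)[C@H](O[Si](C)(C)C(C)(C)C)c2ccc(OCc3ccccc3)cc2)cc1 | intermediate
29 | di(pent-1-en-3-yl) ether whose two groups are (1E,3R,4R,5S)- and (1E,3R,4R,5R)-4-(benzyloxy)-5-[4-(benzyloxy)phenyl]-5-[(tert-butyldimethylsilyl)oxy]-1-(tributylstannyl)pent-1-en-3-yl | c1ccccc1COc1ccc([C@H](O[Si](C)(C)C(C)(C)C)[C@H](OCc2ccccc2)[C@@H](/C=C/[Sn](CCCC)(CCCC)CCCC)O[C@H](/C=C/[Sn](CCCC)(CCCC)CCCC)[C@@H](OCc2ccccc2)[C@H](O[Si](C)(C)C(C)(C)C)c2ccc(OCc3ccccc3)cc2)cc1 | intermediate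
30 | 29 with each tributylstannyl group replaced by a 2,3-bis(benzyloxy)-4-oxocyclobut-2-en-1-yl group (epimers at the two new ring carbons) | c1ccccc1COc1ccc([C@H](O[Si](C)(C)C(C)(C)C)[C@H](OCc2ccccc2)[C@@H](/C=C/C2C(=O)C(OCc3ccccc3)=C2OCc2ccccc2)O[C@H](/C=C/C2C(=O)C(OCc3ccccc3)=C2OCc2ccccc2)[C@@H](OCc2ccccc2)[C@H](O[Si](C)(C)C(C)(C)C)c2ccc(OCc3ccccc3)cc2)cc1 | intermediate (not isolated)
31 | bis(dienylketene): each cyclobutenone of 30 opened to a 2,3-bis(benzyloxy)-1-oxohexa-1,3,5-trienyl chain with ketene and alkenyl group cis | c1ccccc1COc1ccc([C@H](O[Si](C)(C)C(C)(C)C)[C@H](OCc2ccccc2)[C@@H](/C=C/C=C(OCc2ccccc2)\C(OCc2ccccc2)=C=O)O[C@H](/C=C/C=C(OCc2ccccc2)\C(OCc2ccccc2)=C=O)[C@@H](OCc2ccccc2)[C@H](O[Si](C)(C)C(C)(C)C)c2ccc(OCc3ccccc3)cc2)cc1 | intermediate (not isolated)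
32 | bis(cyclohexa-2,4-dienone): each chain of 31 closed to a 4,5-bis(benzyloxy)-6-oxocyclohexa-2,4-dien-1-yl ring (epimers at the two new ring carbons) | c1ccccc1COc1ccc([C@H](O[Si](C)(C)C(C)(C)C)[C@H](OCc2ccccc2)[C@@H](C2C=CC(OCc3ccccc3)=C(OCc3ccccc3)C2=O)O[C@H](C2C=CC(OCc3ccccc3)=C(OCc3ccccc3)C2=O)[C@@H](OCc2ccccc2)[C@H](O[Si](C)(C)C(C)(C)C)c2ccc(OCc3ccccc3)cc2)cc1 | intermediate (not isolated)
33 | dipropyl ether whose two groups are (1R,2R,3S)- and (1R,2R,3R)-2-(benzyloxy)-1-[3,4-bis(benzyloxy)-2-hydroxyphenyl]-3-[4-(benzyloxy)phenyl]-3-[(tert-butyldimethylsilyl)oxy]propyl | c1ccccc1COc1ccc([C@H](O[Si](C)(C)C(C)(C)C)[C@H](OCc2ccccc2)[C@@H](c2ccc(OCc3ccccc3)c(OCc3ccccc3)c2O)O[C@H](c2ccc(OCc3ccccc3)c(OCc3ccccc3)c2O)[C@@H](OCc2ccccc2)[C@H](O[Si](C)(C)C(C)(C)C)c2ccc(OCc3ccccc3)cc2)cc1 | intermediate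
34 | dipropyl ether whose two groups are (1R,2S,3S)- and (1R,2S,3R)-2-(benzyloxy)-1-[3,4-bis(benzyloxy)-2-hydroxyphenyl]-3-[4-(benzyloxy)phenyl]-3-hydroxypropyl | c1ccccc1COc1ccc([C@H](O)[C@H](OCc2ccccc2)[C@@H](c2ccc(OCc3ccccc3)c(OCc3ccccc3)c2O)O[C@H](c2ccc(OCc3ccccc3)c(OCc3ccccc3)c2O)[C@@H](OCc2ccccc2)[C@H](O)c2ccc(OCc3ccccc3)cc2)cc1 | intermediate
35 | (2R,3R,4R)-3,7,8-tris(benzyloxy)-2-[4-(benzyloxy)phenyl]-4-{[(2S,3R,4R)-3,7,8-tris(benzyloxy)-2-[4-(benzyloxy)phenyl]chroman-4-yl]oxy}chromane | c1ccccc1COc1ccc([C@H]2Oc3c(ccc(OCc4ccccc4)c3OCc3ccccc3)[C@@H](O[C@@H]3c4ccc(OCc5ccccc5)c(OCc5ccccc5)c4O[C@@H](c4ccc(OCc5ccccc5)cc4)[C@@H]3OCc3ccccc3)[C@H]2OCc2ccccc2)cc1 | intermediate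
36 | (2R,3R,4R)-2-(4-hydroxyphenyl)-4-{[(2S,3R,4R)-3,7,8-trihydroxy-2-(4-hydroxyphenyl)chroman-4-yl]oxy}chromane-3,7,8-triol (CNP0241481.1) | Oc1ccc([C@H]2Oc3c(ccc(O)c3O)[C@@H](O[C@@H]3c4ccc(O)c(O)c4O[C@@H](c4ccc(O)cc4)[C@@H]3O)[C@H]2O)cc1 | target

## Step count and least certain steps

Total: 22 steps. Longest linear sequence: 13 steps (steps 4 to 9 or 10 to 15, then 16 to 22).

Step 19 (key step). What may go wrong: the second coupling may stall through protodestannylation or homocoupling of the remaining alkenylstannane. During heating, a newly formed ortho phenol may expel the C4 ether oxygen as a quinone methide or add to a dienylketene of the other arm. The cause is that two couplings and two ring expansions must all succeed on one hindered substrate at 100 °C. Fallback: it sets out from 28 and 4 and comes back at 33, without tin. Hydrozirconation of both alkynes of 28 with Cp2Zr(H)Cl in THF gives the bis[(E)-alkenylzirconocene chloride] F1, which is used in solution. Cross-coupling of F1 with 4 under Pd(PPh3)4 at 23 °C gives 30, which is isolated cold and then heated on its own in dilute toluene at 100 °C. Coupling and ring expansion are thereby separated, and no organometallic residue is present while the phenols of 33 form.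

Step 16. What may go wrong: E2 elimination across C3–C4 of the triflate by the hindered alkoxide, ionisation of the triflate with benzyloxy participation and loss of stereochemical fidelity, or silyl migration between the 1,3-related oxygens of the alkoxide. The cause is that both partners are secondary and carry oxygen on the neighbouring carbon. Fallback: the roles of the two arms are exchanged; it sets out from 21 and 12 and comes back at 27. Acylation of the Grignard reagent 14 by 21 gives the (4S,5R) ynone F2, and reduction with Zn(BH4)2 gives the 3,4-anti (3R,4R,5R) alcohol F3, which becomes the alkoxide partner. Reduction of 12 with iBu2AlH gives the (2S,3S) aldehyde F4, addition of the alkynylzinc bromide 24 under chelation gives the 3,4-syn (3S,4R,5S) alcohol F5, and Tf2O converts F5 into the (3S,4S,5S) triflate F6. Displacement of F6 by the sodium alkoxide of F3 inverts C4 of the unit A arm and gives 27.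

Step 5. What may go wrong: low anti selectivity or attack on the other enolate face if magnesium is chelated by the alpha-benzyloxy oxygen and not by the ring carbonyl, and retro-aldol equilibration before silylation. Fallback: a Mukaiyama aldol route; it sets out from 6 and 8 and comes back at 11. 6 and ethanethiol with Et3N give S-ethyl 2-(benzyloxy)ethanethioate F7, and LiN(iPr)2 with Me3SiCl gives the (Z)-silyl ketene thioacetal F8. Addition of F8 to 8 is promoted by Sn(OTf)2, Bu2Sn(OAc)2 and the enantiomer of the proline-derived chiral diamine that delivers the anti (2S,3S) adduct; it gives S-ethyl (2S,3S)-2-(benzyloxy)-3-[4-(benzyloxy)phenyl]-3-hydroxypropanethioate F9. AlMe3 and MeNHOMe·HCl then convert F9 into 11.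

Step 3. What may go wrong: ionisation of the activated alcohol to an alkoxy-stabilised cyclobutenyl cation, followed by loss of a benzyl group to give a dione in place of substitution. Fallback: activation and displacement are separated; it sets out from 3 and comes back at 4. MeSO2Cl and Et3N at −40 °C give the methanesulfonate F10, which is treated with LiCl in acetone at 0 °C to give 4.

Step 22. What may go wrong: over-reduction, that is hydrogenolysis of the C4–O–C4 or C2–O1 bonds while the two slow alkyl benzyl ethers are being removed, and air oxidation of the catechols during isolation. Fallback: it sets out from 35 and comes back at 36 with no new compound. Electron-transfer debenzylation with lithium 4,4'-di-tert-butylbiphenylide in THF at −78 °C is used, followed by an NH4Cl/AcOH quench under argon. The electron should go to the unsubstituted phenyl rings of the benzyl groups in preference to the oxygenated rings, and the phenoxides formed first resist further reduction.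

## Further compounds

F1 | step 19 | 29 with each tributylstannyl group replaced by a chlorobis(cyclopentadienyl)zirconium group | c1ccccc1COc1ccc([C@H](O[Si](C)(C)C(C)(C)C)[C@H](OCc2ccccc2)[C@@H](/C=C/[Zr](Cl)(C2C=CC=C2)C2C=CC=C2)O[C@H](/C=C/[Zr](Cl)(C2C=CC=C2)C2C=CC=C2)[C@@H](OCc2ccccc2)[C@H](O[Si](C)(C)C(C)(C)C)c2ccc(OCc3ccccc3)cc2)cc1
F2 | step 16 | (4S,5R)-4-(benzyloxy)-5-[4-(benzyloxy)phenyl]-5-[(tert-butyldimethylsilyl)oxy]-1-(trimethylsilyl)pent-1-yn-3-one | c1ccccc1COc1ccc([C@@H](O[Si](C)(C)C(C)(C)C)[C@H](OCc2ccccc2)C(=O)C#C[Si](C)(C)C)cc1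
F3 | step 16 | (3R,4R,5R)-4-(benzyloxy)-5-[4-(benzyloxy)phenyl]-5-[(tert-butyldimethylsilyl)oxy]-1-(trimethylsilyl)pent-1-yn-3-ol | c1ccccc1COc1ccc([C@@H](O[Si](C)(C)C(C)(C)C)[C@H](OCc2ccccc2)[C@@H](C#C[Si](C)(C)C)O)cc1
F4 | step 16 | (2S,3S)-2-(benzyloxy)-3-[4-(benzyloxy)phenyl]-3-[(tert-butyldimethylsilyl)oxy]propanal | c1ccccc1COc1ccc([C@H](O[Si](C)(C)C(C)(C)C)[C@H](OCc2ccccc2)C=O)cc1
F5 | step 16 | (3S,4R,5S)-4-(benzyloxy)-5-[4-(benzyloxy)phenyl]-5-[(tert-butyldimethylsilyl)oxy]-1-(trimethylsilyl)pent-1-yn-3-ol | c1ccccc1COc1ccc([C@H](O[Si](C)(C)C(C)(C)C)[C@H](OCc2ccccc2)[C@H](C#C[Si](C)(C)C)O)cc1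
F6 | step 16 | (3S,4S,5S)-4-(benzyloxy)-5-[4-(benzyloxy)phenyl]-5-[(tert-butyldimethylsilyl)oxy]-1-(trimethylsilyl)pent-1-yn-3-yl trifluoromethanesulfonate | c1ccccc1COc1ccc([C@H](O[Si](C)(C)C(C)(C)C)[C@H](OCc2ccccc2)[C@H](C#C[Si](C)(C)C)OS(=O)(=O)C(F)(F)F)cc1
F7 | step 5 | S-ethyl 2-(benzyloxy)ethanethioate | CCSC(=O)COCc1ccccc1
F8 | step 5 | (Z)-{[2-(benzyloxy)-1-(ethylsulfanyl)ethenyl]oxy}trimethylsilane | CCS/C(O[Si](C)(C)C)=C\OCc1ccccc1
F9 | step 5 | S-ethyl (2S,3S)-2-(benzyloxy)-3-[4-(benzyloxy)phenyl]-3-hydroxypropanethioate | c1ccccc1COc1ccc([C@H](O)[C@H](OCc2ccccc2)C(=O)SCC)cc1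
F10 | step 3 | 2,3-bis(benzyloxy)-4-oxocyclobut-2-en-1-yl methanesulfonate (racemic) | O=C1C(OS(C)(=O)=O)C(OCc2ccccc2)=C1OCc1ccccc1
F0 | step 22 | none | none
A1 | alternative 1 | unit A 4-O-(flav-3-en-4-yl) ether, perbenzylated | c9ccccc9COc1ccc([C@H]2Oc3c(ccc(OCc9ccccc9)c3OCc9ccccc9)[C@@H](OC3=C[C@H](c4ccc(OCc9ccccc9)cc4)Oc4c3ccc(OCc9ccccc9)c4OCc9ccccc9)[C@H]2OCc9ccccc9)cc1
A2 | alternative 1 | Cp2Ti(CH2)ClAlMe2 (chloride bridge to aluminium not drawn) | C[Al](C)C[Ti](Cl)(C1C=CC=C1)C1C=CC=C1
A3 | alternative 2 | target as tetrabenzyl ether bis(pivalate) | CC(C)(C)C(=O)Oc1ccc([C@H]2Oc3c(ccc(OCc9ccccc9)c3OCc9ccccc9)[C@@H](O[C@@H]3c4ccc(OCc9ccccc9)c(OCc9ccccc9)c4O[C@@H](c4ccc(OC(=O)C(C)(C)C)cc4)[C@@H]3O)[C@H]2O)cc1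
A4 | alternative 2 | camphorsulfonic acid (racemic) | CC1(C)C2CCC1(CS(=O)(=O)O)C(=O)C2
A5 | alternative 3 | ether-linked diol, erythro on the silyloxy arm and threo on the benzyloxy arm | c9ccccc9COc1ccc([C@H](O)[C@H](O[Si](C)(C)C(C)(C)C)[C@@H](c2ccc(OCc9ccccc9)c(OCc9ccccc9)c2OCC=C)O[C@H](c2ccc(OCc9ccccc9)c(OCc9ccccc9)c2OCC=C)[C@@H](OCc9ccccc9)[C@H](O)c2ccc(OCc9ccccc9)cc2)cc1
A6 | alternative 3 | 4-benzyloxyphenylmagnesium bromide | Br[Mg]c1ccc(OCc2ccccc2)cc1
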